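**Remark on the chemistry.** Lignan locants are used: C7/C7' are the benzylic carbons, C8/C8' the ring-fusion carbons, C9/C9' the methylenes. Ring A is C8–C7–O–C9'–C8' and ring B is C8'–C7'–O–C9–C8. In bicyclic names C1 = C8, C2 = C7, C4 = C9', C5 = C8', C6 = C7', C8 = C9. Ar = 4-(allyloxy)-3-methoxyphenyl.

## The problem

- Compound 15 is a cis-fused 3,7-dioxabicyclo[3.3.0]octane. Ring A and ring B share the C8–C8' bond, and each carries a guaiacyl group on its benzylic ether carbon (C7, C7') on the convex face.
- Four contiguous stereocentres (C7, C8, C8', C7') must be set. C8 is a fully substituted carbinol at the ring fusion, so it cannot be made by a late protonation or hydrogenation.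
- The cis fusion ties C8' to C8, but nothing ties C7 and C7' to them thermodynamically. Guaiacyl benzylic ethers ionise under acid and the exo and endo epimers are close in energy. C7 and C7' therefore have to come from stereospecific, kinetically controlled bond formation.
- A twofold axis through the midpoint of C8–C8' exchanges ring A and ring B. Only OH at C8 against H at C8' breaks it, and this is what defeats a plain dimerisation of two C6–C3 units.
- The free phenols (oxidants, radical chains), the benzylic C–O bonds (acid, hydrogenolysis) and the tertiary alcohol will not survive rough treatment.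
- The enabling feature: in each ring the benzylic ether carbon (C7 in ring A, C7' in ring B) is bonded to a ring-fusion carbon (C8, C8'). If C8' carried a hydroxyl like C8, each O–C7–C8–O unit would be the retron of a trans-epoxide of an (E)-cinnamyl alcohol, opened at its benzylic carbon by the CH2OH (C9', C9) of the other half. The whole bicycle then reduces to an achiral diene diol plus two oxygen atoms.

## Retrosynthesis

**15 ⇒ 14.** The two O–allyl bonds are cut last. Allyl ethers survive alkoxide, hydride, peroxide, acid and tin hydride, and they come off under neutral palladium catalysis. Acid (epimerisation at C7/C7') and hydrogenolysis (cleavage of the ring benzylic C–O bonds) are both avoided.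

**14 ⇒ 13 ⇒ 12 ⇒ 11.** The C8'–H bond is exchanged for a C8'–OH bond, which restores the twofold axis in diol 11. The forward direction is a radical deletion of one oxygen through the cyclic thionocarbonate 12.
- The two bridgehead C–O bonds of 12 are homotopic, so no regiochemical question arises.
- The bridgehead radical can only be reduced to the cis-fused product.
- The neighbouring option, oxidising only one alkene of 8, was set aside. It passes through a vinyl epoxide whose C8–O bond is allylic and conjugated to the second aryl group, and it still needs a stereocontrolled hydroalkoxylation of the remaining styrene. It is kept as a fallback.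

**11 ⇒ 10 ⇒ 9 ⇒ 8.** Both benzylic ether bonds (C7–O in ring A, C7'–O in ring B) are cut, which opens 11 to the C2-symmetric bis-epoxide 9 by way of the mono-cyclised spiro-epoxide 10. Removing both epoxide oxygens gives the achiral (E,E)-diene diol 8.
- This single retrosynthetic operation removes both rings and all four stereocentres.
- The forward reaction needs reagent-controlled epoxidation of two primary allylic alcohols, a reliable substrate class, followed by two 5-endo openings at activated benzylic carbons with inversion.
- Against the neighbouring C7–C8 or C8–C8' cuts, it uses the latent symmetry and sets C7 and C7' stereospecifically instead of by equilibration.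

**8 ⇒ 7 ⇒ 6 ⇒ 2 + 3.** The two allylic alcohols come from the diester 7 and the diacid 6. The C7=C8 and C7'=C8' bonds are cut by a double Stobbe condensation, which proceeds through lactones 4 and 5. The C8–C8' bond is therefore bought with diethyl succinate 3, and no like-polarity coupling has to be invented. The forward reaction must give the (E,E) geometry, which is the thermodynamic one.

**2 ⇒ 1.** Aldehyde 2 is the allyl ether of vanillin 1.

## Roads not taken

**Alternative 1:** the stepwise lactone route, which is the obvious one.
- Cut: ring A ether, then C7–C8 by an aldol reaction, then the C8–OH bond by enolate oxidation.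
- Forward: an enantioenriched trans lactone A1 (ring B as a γ-lactone) is made by an auxiliary-controlled sequence. Its enolate is condensed with 2 at C8 and the resulting lactone is hydroxylated at C8 to give A2. Lactone reduction and two ether closures follow.
- Why the chosen plan is better: C7' and C8' of A1 need their own asymmetric sequence. The aldol of a lactone enolate with an aryl aldehyde gives little control at C7. The hydroxylation must create the fully substituted C8 next to a β-hydroxyl that invites retro-aldol cleavage. The last ether closure runs through a guaiacyl benzylic cation, which scrambles C7. Every stereocentre is set separately, in well over ten steps.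

**Alternative 2:** biomimetic oxidative dimerisation.
- Cut: C8–C8', as a union of two carbons of like polarity.
- Forward: oxidation of ferulic acid (FeCl3/O2 or a peroxidase) couples two phenoxyl radicals at their β-carbons to give the racemic dilactone A3. Bridgehead enolate hydroxylation and reduction of both lactones to ethers would follow.
- Why the chosen plan is better: the radical coupling also gives 8–5' and 8–O–4' dimers and offers no handle for absolute configuration. The bridgehead enolate of A3 has an acyloxy leaving group on C7 and can open by E1cB, the same process that destroys 5 in step 2. Lactone-to-ether reduction has to be done next to ionisable benzylic C–O bonds. In the chosen plan the C8–C8' bond costs nothing and the catalyst sets the absolute configuration.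

**Alternative 3:** Norrish–Yang photocyclisation.
- Cut: C7–C8 of ring A.
- Forward: irradiation of ketone A4 (carbonyl at C8 in ring B, aryl-methyl ether side chain on C8'). A 1,6-hydrogen transfer from the benzylic CH2 gives a 1,5-biradical, and its recombination forms the C7–C8 bond and the tertiary alcohol.
- Why the chosen plan is better: A4 needs C7' and C8' installed enantioselectively first, in roughly six steps, with one centre α to the ketone. Biradical recombination has no reliable control element for the aryl orientation at C7. The electron-rich aryl ethers favour reverse hydrogen transfer and quenching. The step solves half of the stereochemical problem and ignores the symmetry.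

Key step: step 5

## Route

Step 1
Reactants: 1 vanillin (4-hydroxy-3-methoxybenzaldehyde)
Product: 2 4-(allyloxy)-3-methoxybenzaldehyde
Conditions: allyl bromide, K2CO3, acetone, reflux
Reagents that add atoms: allyl bromide, C=CCBr
Why: Williamson ether synthesis on the phenoxide; the allyl ether survives all later steps and is removed at the end without acid or hydrogen.

Step 2
Reactants: 2 4-(allyloxy)-3-methoxybenzaldehyde (2.2 equiv); 3 diethyl succinate
Product: 6 (2E,3E)-2,3-bis[4-(allyloxy)-3-methoxybenzylidene]succinic acid, via aryl paraconic ester 4 (not isolated), via bis-lactone 5 (not isolated)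
Conditions: NaOEt (3 equiv), EtOH, reflux; aq. HCl
Reagents that add atoms: none
Why: One-flask double Stobbe condensation, the classical entry to fulgenic acids: the lactone ester 4 of the first aldol should be enolised at its lactone α-carbon and add a second aldehyde to give 5. Two E1cB ring openings of 5 then place each aryl trans to its carboxyl, the thermodynamically preferred (E,E) geometry.

Step 3
Reactants: 6 (2E,3E)-2,3-bis[4-(allyloxy)-3-methoxybenzylidene]succinic acid
Product: 7 dimethyl (2E,3E)-2,3-bis[4-(allyloxy)-3-methoxybenzylidene]succinate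
Conditions: MeI, K2CO3, DMF, rt
Reagents that add atoms: iodomethane, CI
Why: SN2 O-alkylation of the dicarboxylate; it avoids acid, which could trigger cationic cyclisation of the electron-rich diene.

Step 4
Reactants: 7 dimethyl (2E,3E)-2,3-bis[4-(allyloxy)-3-methoxybenzylidene]succinate
Product: 8 (2E,3E)-2,3-bis[4-(allyloxy)-3-methoxybenzylidene]butane-1,4-diol
Conditions: i-Bu2AlH (5 equiv), CH2Cl2, −78 → 0 °C; aq. potassium sodium tartrate
Reagents that add atoms: none
Why: 1,2-Reduction of both conjugated esters by the aluminium hydride at low temperature; the trisubstituted alkenes keep their geometry and the allyl ethers are inert.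

Step 5
Reactants: 8 (2E,3E)-2,3-bis[4-(allyloxy)-3-methoxybenzylidene]butane-1,4-diol
Product: 11 (1S,2R,5S,6R)-2,6-bis[4-(allyloxy)-3-methoxyphenyl]-3,7-dioxabicyclo[3.3.0]octane-1,5-diol, via bis-epoxide 9 (not isolated), via spiro-epoxy tetrahydrofuranol 10 (not isolated)
Conditions: diisopropyl L-(+)-tartrate (0.30 equiv), Ti(OiPr)4 (0.25 equiv), t-BuOOH (3 equiv, in decane), 4 Å molecular sieves, CH2Cl2, −25 °C; then (+)-10-camphorsulfonic acid (0.1 equiv), −25 → 0 °C
Reagents that add atoms: tert-butyl hydroperoxide, CC(C)(C)OO
Why: Two Sharpless asymmetric epoxidations turn both (E)-2-substituted cinnamyl alcohol units of achiral 8 into trans-epoxides, L-(+)-tartrate delivering oxygen to the face that makes C7, C8, C7' and C8' of 9 all S; a wrong-face event at one alkene gives a separable meso-type diastereomer instead of the enantiomer. Acid then opens the first epoxide at benzylic C7 by the hydroxymethyl oxygen on C9' (ring A, giving 10) and the remaining spiro-epoxide at benzylic C7' by the hydroxymethyl oxygen on C9 (ring B). Both closures are 5-endo-tet epoxide openings, feasible because the 4-alkoxy-3-methoxyphenyl group loosens the benzylic C–O bond in a borderline SN2 transition state; the closest known reaction type is the aryl-directed endo cyclisation of 4-aryl-3,4-epoxy alcohols to 2-aryl-3-hydroxytetrahydrofurans. Regioselectivity rests on the substrate: attack at C7 or C7' forms a five-membered ring at a stabilised benzylic carbon, whereas attack at C8 or C8' would form an oxetane at a fully substituted carbon flanked by two oxygen-bearing carbons. C8 and C8' are set by the catalyst and are not touched afterwards; C7 and C7' are set by inversion, which from the E alkenes places each aryl cis to the adjacent tertiary hydroxyl, the exo position of the bicycle. Because 9 is C2-symmetric, the second epoxide oxygen in 10 lies cis to the new C8 hydroxyl, the only arrangement from which the cis-fused ring B can close. The step needs both alkenes to be epoxidised before any epoxide ionises, which low temperature, catalytic tetravalent titanium, molecular sieves and the late addition of acid are meant to secure.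

Step 6
Reactants: 11 (1S,2R,5S,6R)-2,6-bis[4-(allyloxy)-3-methoxyphenyl]-3,7-dioxabicyclo[3.3.0]octane-1,5-diol
Product: 12 cyclic 1,5-thionocarbonate of 11 (2-thioxo-1,3-dioxolane fused across C1–C5)
Conditions: 1,1'-thiocarbonyldiimidazole (3 equiv), DMAP (cat.), toluene, 110 °C
Reagents that add atoms: 1,1'-thiocarbonyldiimidazole, S=C(n1ccnc1)n1ccnc1
Why: Thioacylation of the cis-1,2-diol on the convex face and closure to the five-membered thionocarbonate; no stereocentre is touched.

Step 7
Reactants: 12 cyclic 1,5-thionocarbonate of 11
Product: 14 (1S,2R,5R,6S)-2,6-bis[4-(allyloxy)-3-methoxyphenyl]-3,7-dioxabicyclo[3.3.0]octan-1-ol, via S-stannyl thiocarbonate 13 (not isolated)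
Conditions: Bu3SnH (2 equiv), AIBN (cat.), toluene, 110 °C; then K2CO3 (cat.), MeOH–H2O, rt
Reagents that add atoms: none
Why: Barton–McCombie-type deoxygenation of a cyclic thionocarbonate: the stannyl radical adds to sulfur and β-scission of a bridgehead C–O bond gives a tertiary radical, which takes hydrogen from Bu3SnH on the convex face because only the cis-fused bicycle is accessible. The two C–O bonds are homotopic under the twofold axis, so either cleavage gives 13, and hydrolytic loss of its stannyl thiocarbonate residue frees the C8 hydroxyl.

Step 8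
Reactants: 14 (1S,2R,5R,6S)-2,6-bis[4-(allyloxy)-3-methoxyphenyl]-3,7-dioxabicyclo[3.3.0]octan-1-ol
Product: 15 8-hydroxypinoresinol, (1S,2R,5R,6S)-2,6-bis(4-hydroxy-3-methoxyphenyl)-3,7-dioxabicyclo[3.3.0]octan-1-ol
Conditions: Pd(PPh3)4 (5 mol%), morpholine (6 equiv), THF, rt
Reagents that add atoms: none
Why: Tsuji–Trost deallylation: zerovalent palladium ionises the aryl allyl ethers to π-allyl complexes that morpholine captures. The neutral conditions leave the benzylic ethers and their configuration untouched.

## Compound list

1 | vanillin (4-hydroxy-3-methoxybenzaldehyde) | COc1cc(C=O)ccc1O | starting material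
2 | 4-(allyloxy)-3-methoxybenzaldehyde | COc1cc(C=O)ccc1OCC=C | intermediate
3 | diethyl succinate | CCOC(=O)CCC(=O)OCC | starting material
4 | ethyl 2-[4-(allyloxy)-3-methoxyphenyl]-5-oxotetrahydrofuran-3-carboxylate (aryl paraconic ester, not isolated, stereoisomer mixture) | CCOC(=O)C1CC(=O)OC1c1ccc(OCC=C)c(OC)c1 | intermediate
5 | 4,8-bis[4-(allyloxy)-3-methoxyphenyl]-3,7-dioxabicyclo[3.3.0]octane-2,6-dione (bis-lactone, not isolated, stereoisomer mixture) | O=C1OC(c3ccc(OCC=C)c(OC)c3)C2C1C(c4ccc(OCC=C)c(OC)c4)OC2=O | intermediate
6 | (2E,3E)-2,3-bis[4-(allyloxy)-3-methoxybenzylidene]succinic acid | OC(=O)/C(=C/c1ccc(OCC=C)c(OC)c1)/C(=C\c1ccc(OCC=C)c(OC)c1)C(=O)O | intermediate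
7 | dimethyl (2E,3E)-2,3-bis[4-(allyloxy)-3-methoxybenzylidene]succinate | COC(=O)/C(=C/c1ccc(OCC=C)c(OC)c1)/C(=C\c1ccc(OCC=C)c(OC)c1)C(=O)OC | intermediate
8 | (2E,3E)-2,3-bis[4-(allyloxy)-3-methoxybenzylidene]butane-1,4-diol | OC/C(=C/c1ccc(OCC=C)c(OC)c1)/C(=C\c1ccc(OCC=C)c(OC)c1)CO | intermediate
9 | [(2S,2'S,3S,3'S)-3,3'-bis[4-(allyloxy)-3-methoxyphenyl]-[2,2'-bioxirane]-2,2'-diyl]dimethanol (not isolated) | OC[C@@]1(O[C@H]1c3ccc(OCC=C)c(OC)c3)[C@@]2(CO)O[C@H]2c4ccc(OCC=C)c(OC)c4 | intermediate
10 | (2S,3S,6R,7S)-2,6-bis[4-(allyloxy)-3-methoxyphenyl]-7-(hydroxymethyl)-1,5-dioxaspiro[2.4]heptan-7-ol (not isolated) | OC[C@]1(O)[C@@H](c3ccc(OCC=C)c(OC)c3)OC[C@@]12O[C@H]2c4ccc(OCC=C)c(OC)c4 | intermediate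
11 | (1S,2R,5S,6R)-2,6-bis[4-(allyloxy)-3-methoxyphenyl]-3,7-dioxabicyclo[3.3.0]octane-1,5-diol | COc1cc([C@H]2OC[C@]3(O)[C@@H](c4ccc(OCC=C)c(OC)c4)OC[C@]23O)ccc1OCC=C | intermediate
12 | cyclic 1,5-thionocarbonate of 11 | COc1cc([C@H]2OC[C@]3(OC(=S)O5)[C@@H](c4ccc(OCC=C)c(OC)c4)OC[C@]235)ccc1OCC=C | intermediate
13 | O-[(1S,2R,5R,6S)-2,6-bis[4-(allyloxy)-3-methoxyphenyl]-3,7-dioxabicyclo[3.3.0]octan-1-yl] S-(tributylstannyl) thiocarbonate (not isolated) | COc1cc([C@H]2OC[C@]3(OC(=O)S[Sn](CCCC)(CCCC)CCCC)[C@@H](c4ccc(OCC=C)c(OC)c4)OC[C@H]23)ccc1OCC=C | intermediate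
14 | (1S,2R,5R,6S)-2,6-bis[4-(allyloxy)-3-methoxyphenyl]-3,7-dioxabicyclo[3.3.0]octan-1-ol | COc1cc([C@H]2OC[C@]3(O)[C@@H](c4ccc(OCC=C)c(OC)c4)OC[C@H]23)ccc1OCC=C | intermediate
15 | 8-hydroxypinoresinol, (1S,2R,5R,6S)-2,6-bis(4-hydroxy-3-methoxyphenyl)-3,7-dioxabicyclo[3.3.0]octan-1-ol | COc1cc([C@H]2OC[C@]3(O)[C@@H](c4ccc(O)c(OC)c4)OC[C@H]23)ccc1O | target

## Step count and risk

Total steps: 8. Longest linear sequence: 8 (vanillin 1 to 15; diethyl succinate 3 enters at step 2).

**Step 5 (key step).**
- The first-formed mono-epoxide is a vinyl epoxide whose C8–O bond is allylic and conjugated to the second aryl group. It may ionise before the second alkene is epoxidised, and the mono-cyclised product is a poor substrate for further titanium tartrate epoxidation.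
- Free rotation in a fully developed benzylic cation could erode the inversion at C7 or C7'.
- Binding of the 1,4-diol to titanium could lower facial selectivity.
- Isopropanol or hydroperoxide could capture the benzylic position in place of the internal hydroxyl.
- Fallback, which oxidises only once and makes the second ring by halocyclisation: from 8, the same catalyst with one equivalent of t-BuOOH should give, after in-flask opening at C7, (2R,3S,4Z)-2-[4-(allyloxy)-3-methoxyphenyl]-4-[4-(allyloxy)-3-methoxybenzylidene]-3-(hydroxymethyl)tetrahydrofuran-3-ol F1. A 5-endo iodoetherification (I2, NaHCO3, MeCN, 0 °C; anti addition, oxygen to benzylic C7') should give the bridgehead iodide (1S,2R,5S,6R)-5-iodo-2,6-bis[4-(allyloxy)-3-methoxyphenyl]-3,7-dioxabicyclo[3.3.0]octan-1-ol F2. Radical deiodination (Bu3SnH, AIBN) returns to the route at 14 and makes steps 6 and 7 unnecessary.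

**Step 6.**
- Ring closure to the thionocarbonate may stall at the mono-thioacyl stage, because both hydroxyls are tertiary and each is flanked by a cis aryl group. Prolonged heating invites elimination.
- Fallback, which uses an acyclic mono-ester as radical precursor: from 11, one equivalent of NaN(SiMe3)2 and methyl chlorooxoacetate should give the mono(methyl oxalate) of 11, F3. Tin hydride reduction of this tertiary oxalate (Bu3SnH, AIBN, toluene, 110 °C) replaces the acylated oxygen by hydrogen and returns at 14. The twofold symmetry again makes the choice of hydroxyl immaterial.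

**Step 2.**
- The one-flask double condensation competes with E1cB opening of 4 to the mono-arylidene half-ester salt, which does not condense further, and with aldehyde consumption by side reactions. The yield may be modest.
- Fallback, stepwise with isolation: from 2 and 3, a single Stobbe condensation gives (E)-3-(ethoxycarbonyl)-4-[4-(allyloxy)-3-methoxyphenyl]but-3-enoic acid F4. Ethylation (EtI, K2CO3) gives diethyl (E)-2-[4-(allyloxy)-3-methoxybenzylidene]succinate F5. A second Stobbe condensation with 2 gives the (2E,3E)-bis(arylidene)succinic acid monoethyl ester F6. Saponification (aq. NaOH) returns at 6.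

## Further compounds

F1 | step 5 | (2R,3S,4Z)-2-[4-(allyloxy)-3-methoxyphenyl]-4-[4-(allyloxy)-3-methoxybenzylidene]-3-(hydroxymethyl)tetrahydrofuran-3-ol | OC[C@]1(O)[C@@H](c2ccc(OCC=C)c(OC)c2)OC/C1=C/c3ccc(OCC=C)c(OC)c3
F2 | step 5 | (1S,2R,5S,6R)-5-iodo-2,6-bis[4-(allyloxy)-3-methoxyphenyl]-3,7-dioxabicyclo[3.3.0]octan-1-ol | COc1cc([C@H]2OC[C@]3(O)[C@@H](c4ccc(OCC=C)c(OC)c4)OC[C@]23I)ccc1OCC=C
F3 | step 6 | mono(methyl oxalate) of 11 | COc1cc([C@H]2OC[C@]3(O)[C@@H](c4ccc(OCC=C)c(OC)c4)OC[C@]23OC(=O)C(=O)OC)ccc1OCC=C
F4 | step 2 | (E)-3-(ethoxycarbonyl)-4-[4-(allyloxy)-3-methoxyphenyl]but-3-enoic acid | CCOC(=O)/C(=C/c1ccc(OCC=C)c(OC)c1)CC(=O)O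
F5 | step 2 | diethyl (E)-2-[4-(allyloxy)-3-methoxybenzylidene]succinate | CCOC(=O)/C(=C/c1ccc(OCC=C)c(OC)c1)CC(=O)OCC
F6 | step 2 | (2E,3E)-2,3-bis[4-(allyloxy)-3-methoxybenzylidene]succinic acid monoethyl ester | CCOC(=O)/C(=C/c1ccc(OCC=C)c(OC)c1)/C(=C\c1ccc(OCC=C)c(OC)c1)C(=O)O
A1 | alternative 1 | (4R,5S)-5-[4-(allyloxy)-3-methoxyphenyl]-4-[(tert-butyldimethylsilyloxy)methyl]dihydrofuran-2(3H)-one | COc1cc([C@H]2OC(=O)C[C@@H]2CO[Si](C)(C)C(C)(C)C)ccc1OCC=C
A2 | alternative 1 | 3-hydroxy-3-[aryl(hydroxy)methyl] derivative of A1 with the C7 and C8 configuration of 15 | COc1cc([C@H]2OC(=O)[C@](O)([C@H](O)c3ccc(OCC=C)c(OC)c3)[C@@H]2CO[Si](C)(C)C(C)(C)C)ccc1OCC=C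
A3 | alternative 2 | 4,8-bis(4-hydroxy-3-methoxyphenyl)-3,7-dioxabicyclo[3.3.0]octane-2,6-dione (racemic; the enantiomer that maps onto 15 is drawn) | COc1cc([C@H]2OC(=O)[C@@H]3[C@@H](c4ccc(O)c(OC)c4)OC(=O)[C@H]23)ccc1O
A4 | alternative 3 | (4R,5S)-5-[4-(allyloxy)-3-methoxyphenyl]-4-{[(4-(allyloxy)-3-methoxyphenyl)methoxy]methyl}dihydrofuran-3(2H)-one | COc1cc([C@H]2OCC(=O)[C@@H]2COCc3ccc(OCC=C)c(OC)c3)ccc1OCC=C
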